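**Plan**

1. Retrosynthesis: the two methyl ethers go back to a C2/C3 dicarboxylate, and ring B (C1–C4, C4a, C8a) is then cut at C2–C3 and at C1–C8a in one operation, leaving two identical (E)-3,4-dimethoxycinnamoyl units.
2. Enabling feature: ring C–C1–C2–CH2O and ring A(C4a)–C4–C3–CH2O are two identical aryl-C3 units joined head to head at C2–C3. Their oxygen-bearing carbons sit on neighbouring ring carbons, so one diol can bridge them, and C8a is ortho to the C4 side chain and para to the C6 methoxy group of ring A.
3. Forward: acid 1 is esterified twice with diol 2 to give bis(cinnamate) 3. One-electron oxidation closes first the nine-membered dilactone (C2–C3) and then ring B (C1–C8a) to give 4. Hydride reduction releases the tether and gives diol 5, and double O-methylation gives phyltetralin 6.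
4. Stereochemistry: C2 and C3 come from the anti-pentane-2,4-diol tether in the first bond formation, and C1 from anti closure of the benzylic cation next to C2. Compound 4 is purified as a single diastereomer before the tether is removed, and no epimerisable centre meets base afterwards.

Key step: step 2

Assumption: induction by the tether in step 2 is inferred from a conformational model (given in step 2), not from experiment; the diol enantiomer that gives the (2S,3S)-diester is chosen by trial.

**Step 1**
Reactants: 1 (E)-3,4-dimethoxycinnamic acid (2 equiv); 2 anti-pentane-2,4-diol, as the enantiomer that leads to the (2S,3S)-diester in step 2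
Product: 3 anti-pentane-2,4-diyl bis[(E)-3-(3,4-dimethoxyphenyl)acrylate]
Conditions: DCC, DMAP (cat.), CH2Cl2, 0 °C to rt
Reagents that add atoms: none
Why: Steglich esterification acylates both secondary hydroxyl groups at oxygen, so the two carbinol centres keep their configuration and the E alkenes are untouched.

**Step 2**
Reactants: 3 anti-pentane-2,4-diyl bis[(E)-3-(3,4-dimethoxyphenyl)acrylate]
Product: 4 cyclic anti-pentane-2,4-diyl (1R,2S,3S)-1-(3,4-dimethoxyphenyl)-6,7-dimethoxy-1,2,3,4-tetrahydronaphthalene-2,3-dicarboxylate (nine-membered dilactone trans-fused to ring B at C2–C3)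
Conditions: 9-mesityl-3,6-di-tert-butyl-10-phenylacridinium tetrafluoroborate (5 mol%), PhSSPh (20 mol%), degassed DCE/HFIP 9:1 (5 mM), 450 nm LEDs, rt
Reagents that add atoms: none
Why: Proposed new method: the photoexcited acridinium should oxidise one 3,4-dimethoxycinnamate to its radical cation, the alkene carbon next to the carbonyl of the tethered neutral cinnamate adds to the same carbon of the radical cation (C2–C3, 9-exo closure of the dilactone ring; only this regiochemistry leaves charge and spin on two 4-methoxybenzylic carbons), the benzylic cation alkylates the other arene at the carbon ortho to its side chain and para to a methoxy group (C1–C8a, ring B in the 6-endo Friedel–Crafts mode), and after proton loss thiophenol formed from PhSSPh gives a hydrogen atom to the remaining benzylic radical (C4 methylene) while the thiyl radical takes the electron back from the acridine radical, so that the step is a redox-neutral isomerisation. The closest known reaction type is the acridinium/disulfide photoredox [4+2] dimerisation of styrenes to 1-aryltetralins, which has not been shown for acceptor-substituted alkenes such as cinnamates or in a tethered, stereocontrolled form; chiral-diol tethers are known only from cinnamate [2+2] photodimerisations. C2 and C3 are set by the tether in the first bond formation: two s-cis enoates bridged through their alkoxy oxygens by the C2-symmetric diol are expected to meet in a C2-symmetric crossed arrangement that gives the trans diester, and with each carbinol C–H eclipsing its C=O and both methyl groups pseudo-equatorial the diol of the required handedness admits the twist of that arrangement that leads to (2S,3S). C1 is set in the Friedel–Crafts closure, where the aryl group takes the pseudo-equatorial position anti to the C2 carboxyl group (1R). The step needs [4+2] instead of [2+2] closure and an intramolecular course: a cyclobutane formed from the same intermediate would be reoxidised and reopened by the catalyst whereas arene alkylation followed by proton loss is irreversible, and high dilution suppresses intermolecular coupling. Stereoisomers of 4 are diastereomers because of the tether and are removed by chromatography and crystallisation before step 3.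

**Step 3**
Reactants: 4 cyclic anti-pentane-2,4-diyl (1R,2S,3S)-1-(3,4-dimethoxyphenyl)-6,7-dimethoxy-1,2,3,4-tetrahydronaphthalene-2,3-dicarboxylate
Product: 5 [(1R,2S,3S)-1-(3,4-dimethoxyphenyl)-6,7-dimethoxy-1,2,3,4-tetrahydronaphthalene-2,3-diyl]dimethanol
Conditions: LiAlH4, THF, 0 °C to rt; aqueous work-up
Reagents that add atoms: none
Why: Lithium aluminium hydride reduction of both lactone carbonyls to primary alcohols opens the nine-membered ring and frees the tether without touching C1, C2 or C3, because hydride addition is much faster than enolisation of the esters.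

**Step 4**
Reactants: 5 [(1R,2S,3S)-1-(3,4-dimethoxyphenyl)-6,7-dimethoxy-1,2,3,4-tetrahydronaphthalene-2,3-diyl]dimethanol
Product: 6 phyltetralin, (1R,2S,3S)-1-(3,4-dimethoxyphenyl)-6,7-dimethoxy-2,3-bis(methoxymethyl)-1,2,3,4-tetrahydronaphthalene
Conditions: NaH, MeI, THF/DMF, 0 °C to rt
Reagents that add atoms: iodomethane, CI
Why: Williamson ether synthesis on the two primary alkoxides gives the bis(methyl ether), and neither the stereocentres nor the aryl ethers are affected by these basic conditions.

**Compound list**

1 | (E)-3,4-dimethoxycinnamic acid | COc1ccc(/C=C/C(=O)O)cc1OC | starting material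
2 | anti-pentane-2,4-diol (one enantiomer; diol stereocentres left unspecified in the SMILES of 2, 3, 4 and F6) | CC(O)CC(C)O | starting material
3 | anti-pentane-2,4-diyl bis[(E)-3-(3,4-dimethoxyphenyl)acrylate] | CC(OC(=O)/C=C/c1ccc(OC)c(OC)c1)CC(C)OC(=O)/C=C/c1ccc(OC)c(OC)c1 | intermediate
4 | cyclic anti-pentane-2,4-diyl (1R,2S,3S)-1-(3,4-dimethoxyphenyl)-6,7-dimethoxy-1,2,3,4-tetrahydronaphthalene-2,3-dicarboxylate | CC1CC(C)OC(=O)[C@H]2Cc3cc(OC)c(OC)cc3[C@@H](c3ccc(OC)c(OC)c3)[C@@H]2C(=O)O1 | intermediate
5 | [(1R,2S,3S)-1-(3,4-dimethoxyphenyl)-6,7-dimethoxy-1,2,3,4-tetrahydronaphthalene-2,3-diyl]dimethanol | OC[C@H]1Cc2cc(OC)c(OC)cc2[C@@H](c2ccc(OC)c(OC)c2)[C@@H]1CO | intermediate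
6 | phyltetralin, (1R,2S,3S)-1-(3,4-dimethoxyphenyl)-6,7-dimethoxy-2,3-bis(methoxymethyl)-1,2,3,4-tetrahydronaphthalene | COC[C@H]1Cc2cc(OC)c(OC)cc2[C@@H](c2ccc(OC)c(OC)c2)[C@@H]1COC | target

Total step count: 4. Longest linear sequence: 4 steps (1 or 2 to 6).

**Steps most likely to fail**

Step 2 (carries the proposed method). The radical cation may take its electron back before the nine-membered ring closes. The two alkenes may also couple with unlike topicity or with poor control of the twist, or stop at a cyclobutane, so that little of the single diastereomer 4 forms.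

The fallback uses known chemistry, sets out from compound 1 and rejoins the route at compound 6. Hydrogenation of 1 (H2, palladium on carbon (Pd/C), EtOAc) gives 3-(3,4-dimethoxyphenyl)propanoic acid F1. Its pivaloyl mixed anhydride (PivCl, Et3N, LiCl, THF) acylates (R)-4-benzyloxazolidin-2-one to give (R)-4-benzyl-3-[3-(3,4-dimethoxyphenyl)propanoyl]oxazolidin-2-one F2. Oxidative homocoupling of its lithium enolate (LiN(iPr)2, THF, −78 °C, then TiCl4) is the established auxiliary-controlled dimerisation of 3-arylpropanoyl oxazolidinones. It should join the two α-carbons (the later C2–C3 bond) as the (2S,3S)-2,3-bis(3,4-dimethoxybenzyl)succinyl bis-imide F3. LiBH4 (THF, trace H2O) removes both auxiliaries and gives (2S,3S)-2,3-bis(3,4-dimethoxybenzyl)butane-1,4-diol F4. NaH/MeI then gives (2S,3S)-2,3-bis(3,4-dimethoxybenzyl)-1,4-dimethoxybutane F5. DDQ in TFA at 0 °C oxidises one benzylic position to the cation, which closes C1–C8a anti to the C2 substituent. This is the known oxidative cyclisation of dibenzylbutane lignans to 1-aryltetralins and should give 6.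

Step 1. Acyl transfer to the hindered secondary diol may stall at the mono-ester while the activated acid is drained off as N-acylurea.

The fallback sets out from compound 2 and rejoins the route at compound 3. Acylation of 2 with acryloyl chloride (Et3N, CH2Cl2, 0 °C) gives anti-pentane-2,4-diyl diacrylate F6. A twofold Mizoroki–Heck arylation with 4-iodo-1,2-dimethoxybenzene (Pd(OAc)2, P(o-tol)3, Et3N, DMF, 90 °C) should then build both E-cinnamate units and deliver 3.

Step 3. Hydride delivery to the strained, hindered dilactone may stop at a lactol or hydroxy-ester stage, or an aluminium enolate may scramble C2 or C3.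

The fallback sets out from compound 4 and rejoins the route at compound 5. Methanolysis of diastereomerically pure 4 (NaOMe, MeOH, reflux) releases the tether and gives dimethyl (1R,2S,3S)-1-(3,4-dimethoxyphenyl)-6,7-dimethoxy-1,2,3,4-tetrahydronaphthalene-2,3-dicarboxylate F7. With C1 fixed, this all-trans diester is the thermodynamic isomer, so equilibration cannot erode the configuration. LiAlH4 reduction of the unhindered diester (THF, 0 °C) then gives 5.

**Further compounds**

F1 | step 2 | 3-(3,4-dimethoxyphenyl)propanoic acid | COc1ccc(CCC(=O)O)cc1OC
F2 | step 2 | (R)-4-benzyl-3-[3-(3,4-dimethoxyphenyl)propanoyl]oxazolidin-2-one | COc1ccc(CCC(=O)N2[C@H](Cc3ccccc3)COC2=O)cc1OC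
F3 | step 2 | (4R,4'R)-3,3'-[(2S,3S)-2,3-bis(3,4-dimethoxybenzyl)butanedioyl]bis(4-benzyloxazolidin-2-one) | COc1ccc(C[C@H](C(=O)N2[C@H](Cc3ccccc3)COC2=O)[C@H](Cc2ccc(OC)c(OC)c2)C(=O)N2[C@H](Cc3ccccc3)COC2=O)cc1OC
F4 | step 2 | (2S,3S)-2,3-bis(3,4-dimethoxybenzyl)butane-1,4-diol | COc1ccc(C[C@H](CO)[C@@H](CO)Cc2ccc(OC)c(OC)c2)cc1OC
F5 | step 2 | (2S,3S)-2,3-bis(3,4-dimethoxybenzyl)-1,4-dimethoxybutane | COc1ccc(C[C@H](COC)[C@@H](COC)Cc2ccc(OC)c(OC)c2)cc1OC
F6 | step 1 | anti-pentane-2,4-diyl diacrylate | C=CC(=O)OC(C)CC(C)OC(=O)C=C
F7 | step 3 | dimethyl (1R,2S,3S)-1-(3,4-dimethoxyphenyl)-6,7-dimethoxy-1,2,3,4-tetrahydronaphthalene-2,3-dicarboxylate | COC(=O)[C@H]1Cc2cc(OC)c(OC)cc2[C@@H](c2ccc(OC)c(OC)c2)[C@@H]1C(=O)OC
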